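**Plan**

- Retrosynthesis first removes the silyl group from the carbinol oxygen, then cuts two bonds of ring A, C1'–C2' and C5'–C6' (dihydrochalcone numbering).
- Enabling feature: ring A is a benzene with the acyl group on C1', hydroxyls on C2' and C4' and the prenyl group on C5'. C2'–C5' therefore map onto a 4-alkyl-1,1,3-trioxygenated buta-1,3-diene, and C1'/C6' onto the two sp carbons of an acyl alkyne.
- The ynone is cut at the C(=O)–C≡C bond (amide plus ethynyl Grignard); the diene is cut between the acetoacetate γ-carbon and the prenyl CH2.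
- Forward: amino acid → α-silyloxy ynone (four steps); acetoacetate → bis(silyloxy) diene (three steps); cycloaddition/aromatization builds ring A, the only ring made (ring B comes with the amino acid); desilylation finishes.
- The single (S) stereocentre comes from O-methyl-L-tyrosine through diazotization with retention and is not touched again.

Key step: step 8

Remark: the double-bond geometry of the mono-silyl enol ether and of the ketene-acetal end of the diene is lost in the aromatic ring; the isomers drawn are those expected to predominate.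
Remark: short-lived species that exist only until the quench (enolates, the magnesium chelate, the diazonium ion and the α-lactone) are described in the Why lines and not numbered.

**Route**

Step 1
Reactants: 1 O-methyl-L-tyrosine
Product: 2 (S)-2-hydroxy-3-(4-methoxyphenyl)propanoic acid
Conditions: NaNO2, 1 M H2SO4 (aq), 0 °C → rt
Reagents that add atoms: water, O
Why: Diazotization of an α-amino acid goes with net retention, because the carboxylate displaces N2 to give a transient α-lactone that water reopens at the same carbon (double inversion), so the (S) centre of 1 should become the (S) carbinol of 2.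

Step 2
Reactants: 2 (S)-2-hydroxy-3-(4-methoxyphenyl)propanoic acid
Product: 3 (S)-2-hydroxy-N-methoxy-3-(4-methoxyphenyl)-N-methylpropanamide
Conditions: MeNHOMe·HCl, EDC·HCl, HOBt, N-methylmorpholine, CH2Cl2, 0 °C → rt
Reagents that add atoms: N,O-dimethylhydroxylamine hydrochloride, CNOC.Cl
Why: Carbodiimide/HOBt amidation of an unprotected α-hydroxy acid is standard; the amine outcompetes the secondary hydroxyl, and without an N-acyl group no oxazolone pathway to racemization exists.

Step 3
Reactants: 3 (S)-2-hydroxy-N-methoxy-3-(4-methoxyphenyl)-N-methylpropanamide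
Product: 4 (S)-2-(tert-butyldimethylsilyloxy)-N-methoxy-3-(4-methoxyphenyl)-N-methylpropanamide
Conditions: TBSCl, imidazole, DMF, rt
Reagents that add atoms: tert-butyldimethylsilyl chloride, CC(C)(C)[Si](C)(C)Cl
Why: Imidazole-promoted silylation of a secondary alcohol is routine, and the TBS ether is chosen to survive the Grignard addition, the cycloaddition and the dilute-acid work-up of step 8.

Step 4
Reactants: 4 (S)-2-(tert-butyldimethylsilyloxy)-N-methoxy-3-(4-methoxyphenyl)-N-methylpropanamide; 5 ethynylmagnesium bromide
Product: 6 (S)-4-(tert-butyldimethylsilyloxy)-5-(4-methoxyphenyl)pent-1-yn-3-one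
Conditions: HC≡CMgBr (0.5 M in THF, excess), THF, 0 °C; inverse quench into cold 1 M HCl
Reagents that add atoms: none
Why: Weinreb ketone synthesis; the magnesium chelate of the tetrahedral adduct persists until the quench, which prevents over-addition and keeps the α-centre intact, and the inverse acidic quench protonates the released N,O-dimethylhydroxylamine before it can add to the ynone.

Step 5
Reactants: 7 methyl acetoacetate; 8 prenyl bromide (1-bromo-3-methylbut-2-ene)
Product: 9 methyl 7-methyl-3-oxooct-6-enoate
Conditions: NaH, THF, 0 °C; n-BuLi, 0 °C; 8, 0 °C → rt; then 1 M HCl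
Reagents that add atoms: none
Why: γ-Alkylation of the acetoacetate dianion; the more basic terminal carbanion should react selectively with the primary allylic bromide by SN2.

Step 6
Reactants: 9 methyl 7-methyl-3-oxooct-6-enoate
Product: 10 methyl (E)-7-methyl-3-(trimethylsilyloxy)octa-2,6-dienoate
Conditions: Me3SiCl, Et3N, hexane, rt; filtration under Ar
Reagents that add atoms: chlorotrimethylsilane, C[Si](C)(C)Cl
Why: O-Silylation of the enolized β-keto ester with amine and chlorosilane is the standard first stage toward 1,3-bis(silyloxy) dienes.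

Step 7
Reactants: 10 methyl (E)-7-methyl-3-(trimethylsilyloxy)octa-2,6-dienoate
Product: 11 (1Z,3Z)-1-methoxy-7-methyl-1,3-bis(trimethylsilyloxy)octa-1,3,6-triene
Conditions: LDA (commercial solution), THF, −78 °C; Me3SiCl, −78 °C → rt; hexane, filtration under Ar; used crude
Reagents that add atoms: chlorotrimethylsilane, C[Si](C)(C)Cl
Why: γ-Deprotonation of the vinylogous ester and O-silylation of the dienolate is the standard route to 1-alkoxy-1,3-bis(silyloxy)-1,3-dienes, with the 4-alkyl group expected trans to C2 (3Z), the geometry that can reach the s-cis conformation.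

Step 8
Reactants: 6 (S)-4-(tert-butyldimethylsilyloxy)-5-(4-methoxyphenyl)pent-1-yn-3-one; 11 (1Z,3Z)-1-methoxy-7-methyl-1,3-bis(trimethylsilyloxy)octa-1,3,6-triene
Product: 14 (S)-2-(tert-butyldimethylsilyloxy)-1-[2,4-dihydroxy-5-(3-methylbut-2-en-1-yl)phenyl]-3-(4-methoxyphenyl)propan-1-one, via cyclohexa-1,4-diene cycloadduct 12 (not isolated), via bis(trimethylsilyl) aryl ether 13 (not isolated)
Conditions: 11 (2 equiv), toluene, 0 °C → rt; then 0.5 M HCl, THF, 0 °C
Reagents that add atoms: none
Why: The electron-rich diene 11 (largest HOMO coefficient at C4) and the electron-poor ynone 6 should combine in a normal-demand, highly asynchronous [4+2] cycloaddition, or its stepwise Mukaiyama–Michael/ring-closure equivalent, in which diene C4 bonds to the terminal alkyne carbon and the ketene-acetal carbon C1 to the acyl-bearing alkyne carbon, giving cyclohexa-1,4-diene 12. Ring A thus closes as a six-membered carbocycle by intermolecular [4+2] union of a four-carbon and a two-carbon unit, both new C–C bonds forming in the same operation. Aromatization follows by 1,4-loss of methanol from the mixed silyl methyl ketal carbon and the doubly allylic C–H of 12 to give 13, whose two aryl trimethylsilyl ethers are hydrolysed in the dilute-acid work-up while the secondary TBS ether stays in place. The closest known reaction type is the Diels–Alder/aromatization of 1-alkoxy-1,3-bis(silyloxy)-1,3-dienes with acetylenic esters and ketones to 2,4-dioxygenated aryl carbonyl compounds. No new stereocentre survives (the two sp3 ring carbons of 12 become aromatic), and the tyrosine-derived centre is not at risk because the medium is neutral and aprotic until the brief cold acid work-up. The selectivities needed are regiochemical, secured by the matched polarization of the 1,1,3-trioxygenated diene and the β-electrophilic ynone, and in the elimination, where methanol rather than silanol must leave, secured because the methoxy oxygen is the more basic leaving group and because any prior Si–O cleavage gives a hemiketal that can only expel methanol.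

Step 9
Reactants: 14 (S)-2-(tert-butyldimethylsilyloxy)-1-[2,4-dihydroxy-5-(3-methylbut-2-en-1-yl)phenyl]-3-(4-methoxyphenyl)propan-1-one
Product: 15 lespeflorin C2, (S)-1-[2,4-dihydroxy-5-(3-methylbut-2-en-1-yl)phenyl]-2-hydroxy-3-(4-methoxyphenyl)propan-1-one
Conditions: HF·pyridine, pyridine, THF, 0 °C → rt
Reagents that add atoms: none
Why: Fluoride-mediated Si–O cleavage under pyridine-buffered, weakly acidic conditions should free the secondary carbinol without enolizing the α-ketol (no epimerization or ketol transposition) and without cyclizing the ortho-prenyl phenol.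

**Compound list**

1 | O-methyl-L-tyrosine, (S)-2-amino-3-(4-methoxyphenyl)propanoic acid | COc1ccc(C[C@H](N)C(=O)O)cc1 | starting material
2 | (S)-2-hydroxy-3-(4-methoxyphenyl)propanoic acid | COc1ccc(C[C@H](O)C(=O)O)cc1 | intermediate
3 | (S)-2-hydroxy-N-methoxy-3-(4-methoxyphenyl)-N-methylpropanamide | COc1ccc(C[C@H](O)C(=O)N(C)OC)cc1 | intermediate
4 | (S)-2-(tert-butyldimethylsilyloxy)-N-methoxy-3-(4-methoxyphenyl)-N-methylpropanamide | COc1ccc(C[C@H](O[Si](C)(C)C(C)(C)C)C(=O)N(C)OC)cc1 | intermediate
5 | ethynylmagnesium bromide | C#C[Mg]Br | starting material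
6 | (S)-4-(tert-butyldimethylsilyloxy)-5-(4-methoxyphenyl)pent-1-yn-3-one | COc1ccc(C[C@H](O[Si](C)(C)C(C)(C)C)C(=O)C#C)cc1 | intermediate
7 | methyl acetoacetate | CC(=O)CC(=O)OC | starting material
8 | prenyl bromide, 1-bromo-3-methylbut-2-ene | CC(C)=CCBr | starting material
9 | methyl 7-methyl-3-oxooct-6-enoate | CC(C)=CCCC(=O)CC(=O)OC | intermediate
10 | methyl (E)-7-methyl-3-(trimethylsilyloxy)octa-2,6-dienoate | COC(=O)/C=C(/O[Si](C)(C)C)CCC=C(C)C | intermediate
11 | (1Z,3Z)-1-methoxy-7-methyl-1,3-bis(trimethylsilyloxy)octa-1,3,6-triene | CO/C(O[Si](C)(C)C)=C/C(O[Si](C)(C)C)=C/CC=C(C)C | intermediate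
12 | (2S)-2-(tert-butyldimethylsilyloxy)-1-[6-methoxy-3-(3-methylbut-2-en-1-yl)-4,6-bis(trimethylsilyloxy)cyclohexa-1,4-dien-1-yl]-3-(4-methoxyphenyl)propan-1-one, mixture of ring diastereomers | COc1ccc(C[C@H](O[Si](C)(C)C(C)(C)C)C(=O)C2=CC(CC=C(C)C)C(O[Si](C)(C)C)=CC2(OC)O[Si](C)(C)C)cc1 | intermediate (not isolated)
13 | (S)-2-(tert-butyldimethylsilyloxy)-3-(4-methoxyphenyl)-1-[5-(3-methylbut-2-en-1-yl)-2,4-bis(trimethylsilyloxy)phenyl]propan-1-one | COc1ccc(C[C@H](O[Si](C)(C)C(C)(C)C)C(=O)c2cc(CC=C(C)C)c(O[Si](C)(C)C)cc2O[Si](C)(C)C)cc1 | intermediate (not isolated)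
14 | (S)-2-(tert-butyldimethylsilyloxy)-1-[2,4-dihydroxy-5-(3-methylbut-2-en-1-yl)phenyl]-3-(4-methoxyphenyl)propan-1-one | COc1ccc(C[C@H](O[Si](C)(C)C(C)(C)C)C(=O)c2cc(CC=C(C)C)c(O)cc2O)cc1 | intermediate
15 | lespeflorin C2, (S)-1-[2,4-dihydroxy-5-(3-methylbut-2-en-1-yl)phenyl]-2-hydroxy-3-(4-methoxyphenyl)propan-1-one | COc1ccc(C[C@H](O)C(=O)c2cc(CC=C(C)C)c(O)cc2O)cc1 | target

**Step count**

Total: 9 steps. Longest linear sequence: 6 steps (steps 1, 2, 3, 4, 8, 9); the diene branch (steps 5–7) joins at step 8.

**Steps most likely to fail**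

Step 8. The moisture-sensitive diene may be protonated or desilylated faster than it adds, the ynone may oligomerize, the sequence may stop at an open-chain Michael adduct, or silanol may be lost in place of methanol so that the ortho oxygen stays methylated. The fallback gives up the ring construction and brings ring A in preformed; it sets out from 4 and returns at 15. Commercial 4,6-dibromoresorcinol F1 would be protected with MOMCl/iPr2NEt as 1,5-dibromo-2,4-bis(methoxymethoxy)benzene F2. Mono bromine–lithium exchange (n-BuLi, THF, −78 °C), then CuBr·SMe2 and prenyl bromide 8, would give 1-bromo-2,4-bis(methoxymethoxy)-5-(3-methylbut-2-en-1-yl)benzene F3. A second exchange and addition of the aryllithium to 4 (Weinreb ketone synthesis) would give (S)-1-[2,4-bis(methoxymethoxy)-5-(3-methylbut-2-en-1-yl)phenyl]-2-(tert-butyldimethylsilyloxy)-3-(4-methoxyphenyl)propan-1-one F4. HCl in MeOH at rt would then remove both MOM groups and the TBS ether to give 15.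

Step 4. The N,O-dimethylhydroxylamine released on collapse of the tetrahedral adduct may add in conjugate fashion to the terminal ynone, or the acidic α-proton may be lost with erosion of configuration. The fallback changes the oxidation level at which the alkyne is introduced; it sets out from 4 and returns at 6. DIBAL-H (THF, −78 °C) would reduce 4 to (S)-2-(tert-butyldimethylsilyloxy)-3-(4-methoxyphenyl)propanal F5, used crude and cold. Addition of 5 would give (4S)-4-(tert-butyldimethylsilyloxy)-5-(4-methoxyphenyl)pent-1-yn-3-ol F6 as a mixture of C3 epimers, which is of no consequence. Dess–Martin oxidation (NaHCO3, CH2Cl2) would give 6 with no amine present.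

Step 9. Cleavage of the hindered secondary TBS ether may be slow enough for enediol-mediated epimerization or α-ketol transposition, or acid-induced chroman formation from the ortho-prenyl phenol, to compete. The fallback replaces the protecting group by one that leaves under much milder conditions; it sets out from 3 and returns at 15. TESCl/imidazole would give (S)-N-methoxy-3-(4-methoxyphenyl)-N-methyl-2-(triethylsilyloxy)propanamide F7, and 5 would convert it into (S)-5-(4-methoxyphenyl)-4-(triethylsilyloxy)pent-1-yn-3-one F8. Cycloaddition with 11 as in step 8 would pass through the triethylsilyl cyclohexa-1,4-diene cycloadduct F9 and the triethylsilyl bis(trimethylsilyl) aryl ether F10 to (S)-1-[2,4-dihydroxy-5-(3-methylbut-2-en-1-yl)phenyl]-3-(4-methoxyphenyl)-2-(triethylsilyloxy)propan-1-one F11. AcOH/THF/H2O at rt would then cleave the TES ether to give 15.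

**Further compounds**

F1 | step 8 | 4,6-dibromoresorcinol | Oc1cc(O)c(Br)cc1Br
F2 | step 8 | 1,5-dibromo-2,4-bis(methoxymethoxy)benzene | COCOc1cc(OCOC)c(Br)cc1Br
F3 | step 8 | 1-bromo-2,4-bis(methoxymethoxy)-5-(3-methylbut-2-en-1-yl)benzene | COCOc1cc(OCOC)c(CC=C(C)C)cc1Br
F4 | step 8 | (S)-1-[2,4-bis(methoxymethoxy)-5-(3-methylbut-2-en-1-yl)phenyl]-2-(tert-butyldimethylsilyloxy)-3-(4-methoxyphenyl)propan-1-one | COc1ccc(C[C@H](O[Si](C)(C)C(C)(C)C)C(=O)c2cc(CC=C(C)C)c(OCOC)cc2OCOC)cc1
F5 | step 4 | (S)-2-(tert-butyldimethylsilyloxy)-3-(4-methoxyphenyl)propanal | COc1ccc(C[C@H](O[Si](C)(C)C(C)(C)C)C=O)cc1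
F6 | step 4 | (4S)-4-(tert-butyldimethylsilyloxy)-5-(4-methoxyphenyl)pent-1-yn-3-ol, mixture of C3 epimers | COc1ccc(C[C@H](O[Si](C)(C)C(C)(C)C)C(O)C#C)cc1
F7 | step 9 | (S)-N-methoxy-3-(4-methoxyphenyl)-N-methyl-2-(triethylsilyloxy)propanamide | COc1ccc(C[C@H](O[Si](CC)(CC)CC)C(=O)N(C)OC)cc1
F8 | step 9 | (S)-5-(4-methoxyphenyl)-4-(triethylsilyloxy)pent-1-yn-3-one | COc1ccc(C[C@H](O[Si](CC)(CC)CC)C(=O)C#C)cc1
F9 | step 9 | (2S)-1-[6-methoxy-3-(3-methylbut-2-en-1-yl)-4,6-bis(trimethylsilyloxy)cyclohexa-1,4-dien-1-yl]-3-(4-methoxyphenyl)-2-(triethylsilyloxy)propan-1-one, mixture of ring diastereomers | COc1ccc(C[C@H](O[Si](CC)(CC)CC)C(=O)C2=CC(CC=C(C)C)C(O[Si](C)(C)C)=CC2(OC)O[Si](C)(C)C)cc1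
F10 | step 9 | (S)-3-(4-methoxyphenyl)-1-[5-(3-methylbut-2-en-1-yl)-2,4-bis(trimethylsilyloxy)phenyl]-2-(triethylsilyloxy)propan-1-one | COc1ccc(C[C@H](O[Si](CC)(CC)CC)C(=O)c2cc(CC=C(C)C)c(O[Si](C)(C)C)cc2O[Si](C)(C)C)cc1
F11 | step 9 | (S)-1-[2,4-dihydroxy-5-(3-methylbut-2-en-1-yl)phenyl]-3-(4-methoxyphenyl)-2-(triethylsilyloxy)propan-1-one | COc1ccc(C[C@H](O[Si](CC)(CC)CC)C(=O)c2cc(CC=C(C)C)c(O)cc2O)cc1
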